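The constant I froze first was the one that ties free substrate to the target it yields. The flasks, readings and questions stood thus:

| flask | substrate | catalyst | remark | time |
|---|---|---|---|---|
| oak | 18 mM | 23 µM | run made earlier |  |
| elm | 18 mM | 12 µM | run made earlier |  |
| birch | 18 mM | 46 µM | run made earlier |  |
| maple | 9 mM | 23 µM | run made earlier |  |
| Wednesday's | 18 mM | 23 µM | a single well-mixed tank run continuously and read at steady state, 80.0 h in it on average |  |
| Saturday's | 18 mM (fed, over 4.00 h) | 23 µM | all but substrate at the start; substrate goes in evenly over 4.00 h, the run ends at 8.0 h | 8.0 h |
| Sunday's | 18 mM | 23 µM | a closed flask charged with all of it at once and left for 8.0 h | 8.0 h |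
| Tuesday's | 18 mM | 23 µM | one stirred flow tank at steady state, fed with the mixture as stated, mean residence time 8.0 h |  |

- oak (time / h: target / %, substrate / %): 2.00: 22.4, 54.3; 4.00: 34.1, 30.5; 6.00: 42.0, 17.9; 8.00: 46.6, 12.7
- elm (time / h: target / %, substrate / %): 2.00: 13.8, 70.0; 4.00: 22.7, 51.1; 6.00: 30.5, 36.5; 8.00: 33.8, 27.4
- birch (time / h: target / %, substrate / %): 1.00: 21.9, 54.5; 3.00: 43.5, 20.3; 5.00: 51.8, 10.3; 8.00: 58.0, 5.3
- maple (time / h: target / %, substrate / %): 2.00: 23.0, 54.8; 4.00: 35.4, 32.3; 6.00: 42.5, 21.7; 8.00: 49.2, 15.5

(readings scatter by 0.5 percentage points)

- the stated concentrations are those of everything mixed, before any reaction; amounts are the same in each set-up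
- the numbers in the tables scatter with a standard deviation of 0.5 percentage points
- the feed brings no volume worth counting
- the earlier runs were made in a closed, stirred flask
- a reading or a percentage of target counts all its forms, free or not
- a reading of substrate is of its free form alone

1. the set-up with the highest amount of target at the outlet or at the end, in percent of the substrate put in ("none" if the first two lie within 2 percentage points) (Wednesday's / Saturday's / Sunday's / Tuesday's / none)
2. amount of target at the outlet or at the end, in percent of the substrate put in, Wednesday's
3. amount of target at the outlet or at the end, in percent of the substrate put in, Saturday's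
4. amount of target at the outlet or at the end, in percent of the substrate put in, Sunday's
5. amount of target at the outlet or at the end, in percent of the substrate put in, Tuesday's

I called it the making constant, a pseudo-first-order constant. Dividing oak's first target reading by the log-mean free substrate over those hours gave 0.150 /h, the target formed per hour per unit of free substrate at 23 µM catalyst. Between oak's last two readings it read 0.152 /h, so I took it as steady through that run. Maple, with half the substrate and the same catalyst, read 0.153 /h. Birch, with 46 µM catalyst, read twice oak's value. So target is this constant times the area under the free-substrate curve, and in a steady tank that area is the residence time times the free share.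

Maple ended with more target than oak, 49.2% against 46.6%, because the share found as neither substrate nor target was smaller in maple, 35.3% against 40.7%, so the same constant had more free substrate to work on, 15.5% against 12.7%.

For the tanks I set x as the making constant times the residence time. I reckoned x/(1 + x) with no loss, and x/(1 + 2x) with a loss as fast as target, as oak's first missing share of 23.3% suggested. That gave Tuesday's 35.3% to 54.5% and Wednesday's 48.0% to 92.3%. Oak's missing share stalled at 40.1% by 6.00 h, so I held Tuesday's near its low end and put Wednesday's, with its far longer stay, inside its range. That low end stood 1.4 percentage points above oak's reading, against a margin of 2 points, and I made no figure for Saturday's, so naming Wednesday's best was my judgement from its range, not a bound. I expected Sunday's to repeat oak.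

The forecast also named Wednesday's, with Wednesday's 78%, Saturday's 44%, Sunday's 47% and Tuesday's 39.5%, which sets Tuesday's above my low end. Its ground for Wednesday's: “long residence drains the reservoir”.

Wednesday's gave the most: 58.3%, against Saturday's 41.4%, Sunday's 46.7% and Tuesday's 35.4%.

    substrate → side product (k = 3.58 × 10⁻⁴ /min)
    substrate + catalyst → catalyst + target (k = 109 /M/min)
    substrate + target ⇌ idle adduct, settled at all times (K = 1100 /M)

Wednesday's tank stood at 4.84% free substrate with 8.32% side product, and its target counts the idle adduct, each as one target. The making constant times the 80.0 h spent there on average times that free share gives 58.1%, against 58.3%. On Tuesday's, with 29.4% free substrate and 8.0 h mean residence time, the same product gives 35.3%, against 35.4%.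

(The readings come from a simulation with made-up constants, noise included.)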